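**Retrosynthetic overview**
1. The last bonds made or broken are the four O–Me bonds and the pyrrole N–CH2 bond. Cutting the N–CH2 bond divides the target into 3,4-bis(6,7-dimethoxyquinolin-5-yl)-1H-pyrrole 28 (twofold Suzuki–Miyaura coupling on a 3,4-dibromopyrrole) and (S)-1-(3-chloropropyl)-3-methylazecane 21.
2. Feature that carries the plan: an imagined transannular C5–C10 bond folds the azecane into a trans-decahydroquinoline (piperidine ring fused to a cyclohexane ring). In it, N1–C8a–C4a–C5–OMs (azecane N1–C10–C5–C6) is a γ-amino sulfonate, so Grob fragmentation of the ring-fusion bond with hydride capture of the iminium ion releases the ten-membered ring.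
3. Bicycle 16 comes from six-membered-ring chemistry. (S)-3-Bromo-2-methylpropan-1-ol brings C2–C4 and the only stereocentre, and lithiated 1,5-dimethoxycyclohexa-1,4-diene brings C5–C10. The nitrogen already carries its silyloxypropyl chain and a Boc group when the C–C bond is made.
4. Ring order: cyclohexane ring (bought as the diene), piperidine ring (enaminone condensation, step 5), ten-membered ring (step 9). The pyrrole and quinoline rings are bought.

Key step: step 9

Assumption: the two pyrrole–quinoline axes are taken to rotate freely at room temperature, so C3 of the azecane is the only stereogenic element to be controlled.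

**Route**

Step 1
Reactants: 1 3-aminopropan-1-ol
Product: 2 3-[(triisopropylsilyl)oxy]propan-1-amine
Conditions: TIPSCl (1.05 equiv), imidazole, CH2Cl2, 0 °C to rt
Reagents that add atoms: triisopropylsilyl chloride, CC(C)[Si](Cl)(C(C)C)C(C)C
Why: Standard silyl ether formation (silyl chloride/imidazole) ends on oxygen because N-silyl amines are hydrolysed on aqueous work-up, and the triisopropylsilyl ether is preferred to a tert-butyldimethylsilyl ether because it has to outlast the acid of step 5.

Step 2
Reactants: 2 3-[(triisopropylsilyl)oxy]propan-1-amine; 3 (S)-3-bromo-2-methylpropan-1-ol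
Product: 5 tert-butyl (R)-(3-hydroxy-2-methylpropyl){3-[(triisopropylsilyl)oxy]propyl}carbamate, via secondary amine 4 (not isolated)
Conditions: 2 (3 equiv), K2CO3, NaI (cat.), MeCN, 70 °C; then Boc2O, rt
Reagents that add atoms: di-tert-butyl dicarbonate, CC(C)(C)OC(=O)OC(=O)OC(C)(C)C
Why: SN2 amination of the primary bromide by an excess of the primary amine (which suppresses double alkylation) is followed by chemoselective N-acylation; the stereocentre is a spectator without acidic hydrogen, and the fully substituted carbamate nitrogen has no N–H that could quench the carbanion of step 4.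

Step 3
Reactants: 5 tert-butyl (R)-(3-hydroxy-2-methylpropyl){3-[(triisopropylsilyl)oxy]propyl}carbamate
Product: 6 tert-butyl (R)-(3-iodo-2-methylpropyl){3-[(triisopropylsilyl)oxy]propyl}carbamate
Conditions: I2, PPh3, imidazole, CH2Cl2, 0 °C to rt, dark
Reagents that add atoms: iodine, II
Why: Appel-type iodination of a primary alcohol through the alkoxyphosphonium salt runs under buffered conditions that leave the Boc group, the silyl ether and the neighbouring stereocentre untouched.

Step 4
Reactants: 6 tert-butyl (R)-(3-iodo-2-methylpropyl){3-[(triisopropylsilyl)oxy]propyl}carbamate; 7 1,5-dimethoxycyclohexa-1,4-diene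
Product: 9 tert-butyl (S)-[3-(2,6-dimethoxycyclohexa-2,5-dien-1-yl)-2-methylpropyl]{3-[(triisopropylsilyl)oxy]propyl}carbamate, via lithiated diene 8 (not isolated)
Conditions: 7 (1.5 equiv), t-BuLi (1.4 equiv), THF, −78 °C; DMPU; then 6, −78 to 0 °C
Reagents that add atoms: none
Why: The CH2 between the two enol ether carbons is the most acidic site of 7, and the pentadienyl anion is alkylated at its central carbon by primary iodides (SN2 alkylation of a masked cyclohexane-1,3-dione, which avoids the O-alkylation of the free dione); the new ring carbon is not stereogenic because the ring is symmetric.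

Step 5
Reactants: 9 tert-butyl (S)-[3-(2,6-dimethoxycyclohexa-2,5-dien-1-yl)-2-methylpropyl]{3-[(triisopropylsilyl)oxy]propyl}carbamate
Product: 12 (S)-3-methyl-1-{3-[(triisopropylsilyl)oxy]propyl}-2,3,4,6,7,8-hexahydroquinolin-5(1H)-one, via Boc-amino dione 10 (not isolated), via ammonium dione trifluoroacetate 11 (not isolated)
Conditions: 1 M aq HCl, THF, rt; then TFA, CH2Cl2, 0 °C, evaporate; then Et3N (1 equiv), PhMe, reflux (Dean–Stark)
Reagents that add atoms: water, O
Why: Enol ether hydrolysis, acidolytic Boc cleavage and intramolecular condensation of the freed secondary amine with one of the two equivalent carbonyl groups (enaminone formation, 6-exo-trig addition then loss of water) close the piperidine ring, and the primary triisopropylsilyl ether should tolerate the short, cold acid treatments.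

Step 6
Reactants: 12 (S)-3-methyl-1-{3-[(triisopropylsilyl)oxy]propyl}-2,3,4,6,7,8-hexahydroquinolin-5(1H)-one
Product: 14 (3S,4aR,8aS)-3-methyl-1-{3-[(triisopropylsilyl)oxy]propyl}octahydroquinolin-5(1H)-one, via lithium enolate 13 (not isolated)
Conditions: Li (5 equiv), NH3(l)/THF, t-BuOH (1 equiv), −78 to −33 °C; then solid NH4Cl
Reagents that add atoms: none
Why: In this dissolving-metal (Birch-type) conjugate reduction of a vinylogous amide, the C8a carbanion is protonated along the axis that leads to the chair–chair trans fusion with the C3 methyl group equatorial, the enolate shields the carbonyl group from further reduction, and protonation at C4a gives the more stable trans-fused ketone.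

Step 7
Reactants: 14 (3S,4aR,8aS)-3-methyl-1-{3-[(triisopropylsilyl)oxy]propyl}octahydroquinolin-5(1H)-one
Product: 15 (3S,4aR,5R,8aS)-3-methyl-1-{3-[(triisopropylsilyl)oxy]propyl}decahydroquinolin-5-ol
Conditions: NaOMe (0.1 equiv), MeOH, rt; then NaBH4, −20 °C
Reagents that add atoms: none
Why: Catalytic methoxide first lets C4a (enolisation) and C8a (retro-aza-Michael/aza-Michael) settle in the most stable trans-fused isomer with equatorial methyl, then the small hydride attacks the cyclohexanone along the axial trajectory (borohydride reduction) and sets C5 as the equatorial (5R) alcohol.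

Step 8
Reactants: 15 (3S,4aR,5R,8aS)-3-methyl-1-{3-[(triisopropylsilyl)oxy]propyl}decahydroquinolin-5-ol
Product: 16 (3S,4aR,5R,8aS)-3-methyl-1-{3-[(triisopropylsilyl)oxy]propyl}decahydroquinolin-5-yl methanesulfonate
Conditions: MsCl, Et3N, CH2Cl2, −10 °C; cold aq NaHCO3 work-up, used at once
Reagents that add atoms: methanesulfonyl chloride, CS(=O)(=O)Cl
Why: Sulfonylation of the equatorial secondary alcohol proceeds with retention at C5, the tertiary amine cannot be acylated, and the low temperature keeps the γ-amino mesylate from ionising early.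

Step 9
Reactants: 16 (3S,4aR,5R,8aS)-3-methyl-1-{3-[(triisopropylsilyl)oxy]propyl}decahydroquinolin-5-yl methanesulfonate
Product: 18 (S,E)-3-methyl-1-{3-[(triisopropylsilyl)oxy]propyl}-1,2,3,4,7,8,9,10-octahydroazecine, via ten-membered iminium mesylate 17 (not isolated)
Conditions: NaBH4 (6 equiv, in portions), anhydrous EtOH, 60 °C
Reagents that add atoms: none
Why: Nitrogen inversion puts the N-propyl chain axial and the lone pair equatorial, so that the lone pair, the C8a–C4a bond and the equatorial C5–OMs bond form one anti-periplanar zig-zag; ionisation is then concerted with cleavage of the ring-fusion bond, N1=C8a(+) and C4a=C5 form as mesylate leaves, and the borohydride already in the flask reduces iminium ion 17 to the tertiary amine. The closest known reaction type is the Grob fragmentation of γ-amino sulfonates, known for N-alkyl-trans-decahydroquinolin-5-yl sulfonates, coupled with hydride capture. No bond is formed to close the ten-membered ring: it is the perimeter of the bicycle and is released when the shared bond breaks, so no medium-ring cyclisation has to be paid for. No stereocentre is created (C4a, C5 and C8a are erased, C3 is untouched), and the alkene is E because C4 and C6 are anti about C4a–C5 in the trans-fused chair–chair. Fragmentation must beat substitution and elimination: an equatorial leaving group has only C–C bonds anti to it, so E2 finds no aligned hydrogen, and the equatorial C3 methyl group leaves the axial site on nitrogen free of a syn-axial clash. Hydride capture must beat loss of the ring, so water is excluded (hydration of 17 would open it to an acyclic amino aldehyde that borohydride reduces irreversibly, whereas ethanol adds only reversibly), and prompt reduction also forestalls transannular re-closure of the alkene onto the iminium carbon.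

Step 10
Reactants: 18 (S,E)-3-methyl-1-{3-[(triisopropylsilyl)oxy]propyl}-1,2,3,4,7,8,9,10-octahydroazecine
Product: 19 (S)-3-methyl-1-{3-[(triisopropylsilyl)oxy]propyl}azecane
Conditions: H2 (1 atm), Pd/C, EtOH, rt
Reagents that add atoms: none
Why: Heterogeneous hydrogenation of a strained disubstituted E-alkene is fast and removes the only unsaturation without touching C3 or the silyl ether.

Step 11
Reactants: 19 (S)-3-methyl-1-{3-[(triisopropylsilyl)oxy]propyl}azecane
Product: 20 (S)-3-(3-methylazecan-1-yl)propan-1-ol
Conditions: TBAF, THF, rt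
Reagents that add atoms: none
Why: Fluoride-driven Si–O cleavage (desilylation) is orthogonal to the tertiary amine, and the lipophilic amino alcohol can be purified by acid–base extraction.

Step 12
Reactants: 20 (S)-3-(3-methylazecan-1-yl)propan-1-ol
Product: 21 (S)-1-(3-chloropropyl)-3-methylazecane hydrochloride
Conditions: SOCl2, CHCl3, 0 °C to reflux; evaporate
Reagents that add atoms: thionyl chloride, O=S(Cl)Cl
Why: Chlorodehydroxylation runs through the chlorosulfite (SN2 by chloride), and the HCl released protonates the amine, so the product is kept as a salt that cannot close to an azetidinium ion.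

Step 13
Reactants: 22 6,7-dimethoxyquinoline
Product: 23 5-bromo-6,7-dimethoxyquinoline
Conditions: NBS (1.05 equiv), TFA, 0 °C to rt
Reagents that add atoms: N-bromosuccinimide, O=C1CCC(=O)N1Br
Why: In this electrophilic aromatic bromination of the N-protonated quinoline the 7-methoxy group is tied up in conjugation with the pyridinium nitrogen and C8 lies next to the charged ring, so the 6-methoxy group should direct bromine to its α-type ortho position C5.

Step 14
Reactants: 23 5-bromo-6,7-dimethoxyquinoline
Product: 24 6,7-dimethoxy-5-(4,4,5,5-tetramethyl-1,3,2-dioxaborolan-2-yl)quinoline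
Conditions: B2pin2, PdCl2(dppf) (5 mol %), KOAc, 1,4-dioxane, 90 °C
Reagents that add atoms: bis(pinacolato)diboron, CC1(C)OB(OC1(C)C)B1OC(C)(C)C(C)(C)O1
Why: Miyaura borylation of an aryl bromide with the weak base acetate avoids homocoupling and avoids organolithium reagents, which would add to C2 of the quinoline.

Step 15
Reactants: 25 1-(triisopropylsilyl)-1H-pyrrole
Product: 26 3,4-dibromo-1-(triisopropylsilyl)-1H-pyrrole
Conditions: NBS (2.0 equiv), THF, −78 °C to rt
Reagents that add atoms: N-bromosuccinimide, O=C1CCC(=O)N1Br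
Why: In this electrophilic bromination the bulky N-silyl group screens C2 and C5, so both brominations go to the β-positions C3 and C4.

Step 16
Reactants: 24 6,7-dimethoxy-5-(4,4,5,5-tetramethyl-1,3,2-dioxaborolan-2-yl)quinoline; 26 3,4-dibromo-1-(triisopropylsilyl)-1H-pyrrole
Product: 28 5,5'-(1H-pyrrole-3,4-diyl)bis(6,7-dimethoxyquinoline), via N-silyl diarylpyrrole 27 (not isolated)
Conditions: 24 (2.6 equiv), Pd2(dba)3 (5 mol %), SPhos (20 mol %), K3PO4, PhMe/H2O, 100 °C; then TBAF, THF, rt
Reagents that add atoms: none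
Why: In this twofold Suzuki–Miyaura coupling the electron-rich, bulky biaryl phosphine speeds up oxidative addition into the bromopyrrole and the coupling of the di-ortho-substituted boronate, and fluoride then removes the N-silyl group.

Step 17
Reactants: 28 5,5'-(1H-pyrrole-3,4-diyl)bis(6,7-dimethoxyquinoline); 21 (S)-1-(3-chloropropyl)-3-methylazecane hydrochloride
Product: 30 (S)-5,5'-{1-[3-(3-methylazecan-1-yl)propyl]-1H-pyrrole-3,4-diyl}bis(6,7-dimethoxyquinoline), via sodium pyrrolide 29 (not isolated)
Conditions: NaH (3.5 equiv), DMF, 0 °C; then 21, NaI (cat.), 60 °C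
Reagents that add atoms: none
Why: The pyrrolide anion, far more nucleophilic than the quinoline nitrogens, is N-alkylated (SN2) by the primary chloride under iodide catalysis, and should the free base first close to the spiro azetidinium ion, its opening at a four-ring CH2 gives the same product.

Step 18
Reactants: 30 (S)-5,5'-{1-[3-(3-methylazecan-1-yl)propyl]-1H-pyrrole-3,4-diyl}bis(6,7-dimethoxyquinoline)
Product: 31 target
Conditions: BBr3 (15 equiv), CH2Cl2, −78 °C to rt; then H2O, pH 7 buffer, under Ar
Reagents that add atoms: none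
Why: Lewis-acid cleavage of aryl methyl ethers with BBr3 needs an excess because the three basic nitrogens bind the reagent first; C3 is remote from the reaction, and work-up under argon protects the catechols from air oxidation.

**Compound list**
1 | 3-aminopropan-1-ol | NCCCO | starting material
2 | 3-[(triisopropylsilyl)oxy]propan-1-amine | NCCCO[Si](C(C)C)(C(C)C)C(C)C | intermediate
3 | (S)-3-bromo-2-methylpropan-1-ol | C[C@H](CBr)CO | starting material
4 | (R)-2-methyl-3-({3-[(triisopropylsilyl)oxy]propyl}amino)propan-1-ol | C[C@H](CNCCCO[Si](C(C)C)(C(C)C)C(C)C)CO | intermediate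
5 | tert-butyl (R)-(3-hydroxy-2-methylpropyl){3-[(triisopropylsilyl)oxy]propyl}carbamate | C[C@H](CN(CCCO[Si](C(C)C)(C(C)C)C(C)C)C(=O)OC(C)(C)C)CO | intermediate
6 | tert-butyl (R)-(3-iodo-2-methylpropyl){3-[(triisopropylsilyl)oxy]propyl}carbamate | C[C@H](CN(CCCO[Si](C(C)C)(C(C)C)C(C)C)C(=O)OC(C)(C)C)CI | intermediate
7 | 1,5-dimethoxycyclohexa-1,4-diene | COC1=CCC=C(OC)C1 | starting material
8 | (2,6-dimethoxycyclohexa-2,5-dien-1-yl)lithium | [Li]C1C(OC)=CCC=C1OC | intermediate
9 | tert-butyl (S)-[3-(2,6-dimethoxycyclohexa-2,5-dien-1-yl)-2-methylpropyl]{3-[(triisopropylsilyl)oxy]propyl}carbamate | C[C@H](CN(CCCO[Si](C(C)C)(C(C)C)C(C)C)C(=O)OC(C)(C)C)CC1C(OC)=CCC=C1OC | intermediate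
10 | tert-butyl (S)-[3-(2,6-dioxocyclohexyl)-2-methylpropyl]{3-[(triisopropylsilyl)oxy]propyl}carbamate | C[C@H](CN(CCCO[Si](C(C)C)(C(C)C)C(C)C)C(=O)OC(C)(C)C)CC1C(=O)CCCC1=O | intermediate
11 | (S)-3-(2,6-dioxocyclohexyl)-2-methyl-N-{3-[(triisopropylsilyl)oxy]propyl}propan-1-aminium trifluoroacetate | C[C@H](C[NH2+]CCCO[Si](C(C)C)(C(C)C)C(C)C)CC1C(=O)CCCC1=O.[O-]C(=O)C(F)(F)F | intermediate
12 | (S)-3-methyl-1-{3-[(triisopropylsilyl)oxy]propyl}-2,3,4,6,7,8-hexahydroquinolin-5(1H)-one | C[C@H]1CC2=C(CCCC2=O)N(CCCO[Si](C(C)C)(C(C)C)C(C)C)C1 | intermediate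
13 | lithium (3S,8aS)-3-methyl-1-{3-[(triisopropylsilyl)oxy]propyl}-1,2,3,4,6,7,8,8a-octahydroquinolin-5-olate | C[C@@H]1CN(CCCO[Si](C(C)C)(C(C)C)C(C)C)[C@H]2CCCC([O-])=C2C1.[Li+] | intermediate
14 | (3S,4aR,8aS)-3-methyl-1-{3-[(triisopropylsilyl)oxy]propyl}octahydroquinolin-5(1H)-one (trans-fused, methyl equatorial) | C[C@@H]1CN(CCCO[Si](C(C)C)(C(C)C)C(C)C)[C@H]2CCCC(=O)[C@@H]2C1 | intermediate
15 | (3S,4aR,5R,8aS)-3-methyl-1-{3-[(triisopropylsilyl)oxy]propyl}decahydroquinolin-5-ol (equatorial OH) | C[C@@H]1CN(CCCO[Si](C(C)C)(C(C)C)C(C)C)[C@H]2CCC[C@@H](O)[C@@H]2C1 | intermediate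
16 | (3S,4aR,5R,8aS)-3-methyl-1-{3-[(triisopropylsilyl)oxy]propyl}decahydroquinolin-5-yl methanesulfonate | C[C@@H]1CN(CCCO[Si](C(C)C)(C(C)C)C(C)C)[C@H]2CCC[C@@H](OS(C)(=O)=O)[C@@H]2C1 | intermediate
17 | (S,5E)-3-methyl-1-{3-[(triisopropylsilyl)oxy]propyl}-2,3,4,7,8,9-hexahydroazecin-1-ium methanesulfonate | C[C@H]1C/C=C/CCCC=[N+](CCCO[Si](C(C)C)(C(C)C)C(C)C)C1.CS(=O)(=O)[O-] | intermediate
18 | (S,E)-3-methyl-1-{3-[(triisopropylsilyl)oxy]propyl}-1,2,3,4,7,8,9,10-octahydroazecine | C[C@H]1C/C=C/CCCCN(CCCO[Si](C(C)C)(C(C)C)C(C)C)C1 | intermediate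
19 | (S)-3-methyl-1-{3-[(triisopropylsilyl)oxy]propyl}azecane | C[C@H]1CCCCCCCN(CCCO[Si](C(C)C)(C(C)C)C(C)C)C1 | intermediate
20 | (S)-3-(3-methylazecan-1-yl)propan-1-ol | C[C@H]1CCCCCCCN(CCCO)C1 | intermediate
21 | (S)-1-(3-chloropropyl)-3-methylazecane hydrochloride | C[C@H]1CCCCCCCN(CCCCl)C1.Cl | intermediate
22 | 6,7-dimethoxyquinoline | COc1cc2ncccc2cc1OC | starting material
23 | 5-bromo-6,7-dimethoxyquinoline | COc1cc2ncccc2c(Br)c1OC | intermediate
24 | 6,7-dimethoxy-5-(4,4,5,5-tetramethyl-1,3,2-dioxaborolan-2-yl)quinoline | COc1cc2ncccc2c(B2OC(C)(C)C(C)(C)O2)c1OC | intermediate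
25 | 1-(triisopropylsilyl)-1H-pyrrole | CC(C)[Si](C(C)C)(C(C)C)n1cccc1 | starting material
26 | 3,4-dibromo-1-(triisopropylsilyl)-1H-pyrrole | CC(C)[Si](C(C)C)(C(C)C)n1cc(Br)c(Br)c1 | intermediate
27 | 5,5'-[1-(triisopropylsilyl)-1H-pyrrole-3,4-diyl]bis(6,7-dimethoxyquinoline) | COc1cc2ncccc2c(-c2cn([Si](C(C)C)(C(C)C)C(C)C)cc2-c2c(OC)c(OC)cc3ncccc23)c1OC | intermediate
28 | 5,5'-(1H-pyrrole-3,4-diyl)bis(6,7-dimethoxyquinoline) | COc1cc2ncccc2c(-c2c[nH]cc2-c2c(OC)c(OC)cc3ncccc23)c1OC | intermediate
29 | sodium 3,4-bis(6,7-dimethoxyquinolin-5-yl)pyrrol-1-ide | COc1cc2ncccc2c(-c2c[n-]cc2-c2c(OC)c(OC)cc3ncccc23)c1OC.[Na+] | intermediate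
30 | (S)-5,5'-{1-[3-(3-methylazecan-1-yl)propyl]-1H-pyrrole-3,4-diyl}bis(6,7-dimethoxyquinoline) | C[C@H]1CCCCCCCN(CCCn2cc(-c3c(OC)c(OC)cc4ncccc34)c(-c3c(OC)c(OC)cc4ncccc34)c2)C1 | intermediate
31 | (S)-5,5'-{1-[3-(3-methylazecan-1-yl)propyl]-1H-pyrrole-3,4-diyl}bis(quinoline-6,7-diol) | C[C@H]1CCCCCCCN(CCCn2cc(-c3c(O)c(O)cc4ncccc34)c(-c3c(O)c(O)cc4ncccc34)c2)C1 | target

**Step count**
Total step count: 18.
Longest linear sequence: 14 steps (steps 1–12, 17 and 18).

**Steps most likely to fail**

Step 9.
- What may go wrong: ionisation may occur without cleavage of the ring-fusion bond (solvolysis or transannular re-closure) if the invertomer with the axial N-chain is too thinly populated. The solvent may open the iminium ion before hydride arrives. The liberated borane may be taken up by the amine or by the strained E-alkene.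
- Fallback, from iodide 6 back to 19: the ten-membered ring is closed by olefin metathesis on a tertiary amide instead of being released from a bicycle. Allylmagnesium bromide with catalytic Li2CuCl4 in THF couples with 6 to give tert-butyl (S)-(2-methylhex-5-en-1-yl){3-[(triisopropylsilyl)oxy]propyl}carbamate F1. TFA in CH2Cl2 frees (S)-2-methyl-N-{3-[(triisopropylsilyl)oxy]propyl}hex-5-en-1-amine F2. Pent-4-enoyl chloride and Et3N give (S)-N-(2-methylhex-5-en-1-yl)-N-{3-[(triisopropylsilyl)oxy]propyl}pent-4-enamide F3. Ring-closing metathesis with the second-generation Grubbs catalyst at high dilution in refluxing CH2Cl2 should give (S)-9-methyl-1-{3-[(triisopropylsilyl)oxy]propyl}-3,4,7,8,9,10-hexahydroazecin-2(1H)-one F4, whose alkene geometry is irrelevant. Hydrogenation over Pd/C gives (S)-9-methyl-1-{3-[(triisopropylsilyl)oxy]propyl}azecan-2-one F5, and LiAlH4 in THF reduces the lactam to 19.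

Step 6.
- What may go wrong: electron transfer to the electron-rich vinylogous amide may be sluggish, the ketone may be over-reduced, or the facial control of the protonation at C8a may be poor.
- Fallback, from 12 back to 14: the alkene is saturated on a metal surface and the ring fusion is corrected afterwards by equilibration. Hydrogenation over PtO2 in AcOH (syn addition to C4a=C8a from the face opposite the methyl group, with reduction of the ketone) should give cis-fused (3S,4aR,8aR)-3-methyl-1-{3-[(triisopropylsilyl)oxy]propyl}decahydroquinolin-5-ol F6. Swern oxidation gives cis-fused (3S,4aR,8aR)-3-methyl-1-{3-[(triisopropylsilyl)oxy]propyl}octahydroquinolin-5(1H)-one F7. NaOMe in warm MeOH then equilibrates C4a by enolisation and C8a by retro-aza-Michael/aza-Michael addition towards the most stable isomer 14.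

Step 16.
- What may go wrong: the di-ortho-substituted boronate may suffer protodeboronation, oxidative addition into the electron-rich bromopyrrole may be slow, the reaction may stall after the first coupling, or the N-silyl group may be lost early.
- Fallback, from 26 and 23 back to 27 and, after the TBAF treatment of step 16, to 28: the polarity of the coupling is reversed. Twofold Miyaura borylation of 26 (B2pin2, PdCl2(dppf), KOAc, dioxane) gives 3,4-bis(4,4,5,5-tetramethyl-1,3,2-dioxaborolan-2-yl)-1-(triisopropylsilyl)-1H-pyrrole F8. This is coupled with two equivalents of bromide 23 (Pd2(dba)3, SPhos, K3PO4). Boron then sits on the less hindered pyrrole carbons, palladium inserts into the more willing quinolinyl bromide, and step 14 is no longer needed.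

**Further compounds**
F1 | step 9 | tert-butyl (S)-(2-methylhex-5-en-1-yl){3-[(triisopropylsilyl)oxy]propyl}carbamate | C[C@H](CN(CCCO[Si](C(C)C)(C(C)C)C(C)C)C(=O)OC(C)(C)C)CCC=C
F2 | step 9 | (S)-2-methyl-N-{3-[(triisopropylsilyl)oxy]propyl}hex-5-en-1-amine | C[C@H](CNCCCO[Si](C(C)C)(C(C)C)C(C)C)CCC=C
F3 | step 9 | (S)-N-(2-methylhex-5-en-1-yl)-N-{3-[(triisopropylsilyl)oxy]propyl}pent-4-enamide | C[C@H](CN(CCCO[Si](C(C)C)(C(C)C)C(C)C)C(=O)CCC=C)CCC=C
F4 | step 9 | (S)-9-methyl-1-{3-[(triisopropylsilyl)oxy]propyl}-3,4,7,8,9,10-hexahydroazecin-2(1H)-one (alkene geometry not fixed) | C[C@H]1CCC=CCCC(=O)N(CCCO[Si](C(C)C)(C(C)C)C(C)C)C1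
F5 | step 9 | (S)-9-methyl-1-{3-[(triisopropylsilyl)oxy]propyl}azecan-2-one | C[C@H]1CCCCCCC(=O)N(CCCO[Si](C(C)C)(C(C)C)C(C)C)C1
F6 | step 6 | (3S,4aR,8aR)-3-methyl-1-{3-[(triisopropylsilyl)oxy]propyl}decahydroquinolin-5-ol (cis-fused, C5 not fixed) | C[C@@H]1CN(CCCO[Si](C(C)C)(C(C)C)C(C)C)[C@@H]2CCCC(O)[C@@H]2C1
F7 | step 6 | (3S,4aR,8aR)-3-methyl-1-{3-[(triisopropylsilyl)oxy]propyl}octahydroquinolin-5(1H)-one (cis-fused) | C[C@@H]1CN(CCCO[Si](C(C)C)(C(C)C)C(C)C)[C@@H]2CCCC(=O)[C@@H]2C1
F8 | step 16 | 3,4-bis(4,4,5,5-tetramethyl-1,3,2-dioxaborolan-2-yl)-1-(triisopropylsilyl)-1H-pyrrole | CC(C)[Si](C(C)C)(C(C)C)n1cc(B2OC(C)(C)C(C)(C)O2)c(B2OC(C)(C)C(C)(C)O2)c1
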